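**Plan**

- Retrosynthetic cuts: (i) the aryl C5–CH2 bond to the C10 side chain (Negishi coupling); (ii) the O1–C2 bond of the dihydrofuran, traced back through a 1,2-aryloxy shift to the O1–C(CH3)2 bond of a 2,2-dimethylchroman-3-ol; (iii) the pyran ring into 3-methylbut-2-enal and a benzophenone with two equivalent ortho-hydroxyls; (iv) the diaryl ketone bond (Friedel–Crafts); (v) the Cα–CH2 bond of the side chain (auxiliary-controlled alkylation).
- Forward order: benzophenone, then the six-membered 2H-chromene ring (oxa-6π), epoxide, chroman-3-ol, contraction to the five-membered 2-(2-hydroxypropan-2-yl)-2,3-dihydrobenzofuran, iodination at C5, side chain joined, acetates removed.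
- Enabling feature: in the chroman ring (O1, C2, C3, C4, C4a, C8a) the ring oxygen O1 lies β and antiperiplanar to a leaving group on C3, and the gem-dimethyl carbon C2 can carry positive charge. When O1 moves from C2 to C3, C2 leaves the ring and becomes the carbinol carbon, so the five-membered ring (O1, C3, C4, C4a, C8a) and the tertiary alcohol arise together.
- Stereochemistry: the dihydrofuran C2 (S) comes from the (3R) centre of the chromanol, set by (R,R)-(salen)MnCl epoxidation of the chromene and inverted in the shift. The side-chain centre (R in the target) comes from alkylation of the dienolate of an (S)-4-benzyloxazolidinone imide.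

Key step: step 7

Remark: the (R,R)-(salen)MnCl catalyst is assumed to deliver oxygen to chromene 8 with the same facial sense as to the parent 2,2-dimethyl-2H-chromene, giving the (3R,4R)-epoxide. Chroman numbering is used up to compound 11 and benzofuran numbering from compound 12 on.

**Route**

Step 1
Reactants: 1 meta-acetoxybenzoic acid (3-acetoxybenzoic acid); 2 phloroglucinol trimethyl ether (1,3,5-trimethoxybenzene)
Product: 4 (3-acetoxyphenyl)(2,4,6-trimethoxyphenyl)methanone, via 3-acetoxybenzoyl chloride 3 (not isolated)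
Conditions: (COCl)2, DMF (cat.), CH2Cl2, 0 °C → rt; then 2, AlCl3 (1.1 equiv), CH2Cl2, −10 → 0 °C
Reagents that add atoms: none
Why: Friedel–Crafts acylation of the symmetric, highly nucleophilic arene by the acid chloride made in the flask should stop at the mono-ketone, because the product is deactivated and hindered, and the aryl acetate tolerates AlCl3 in the cold.

Step 2
Reactants: 4 (3-acetoxyphenyl)(2,4,6-trimethoxyphenyl)methanone
Product: 5 (2,6-dihydroxy-4-methoxyphenyl)(3-hydroxyphenyl)methanone
Conditions: AlCl3 (6 equiv), CH2Cl2, 0 → 40 °C; then MeOH, 2 M HCl, 50 °C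
Reagents that add atoms: none
Why: Chelation-directed Lewis-acid O-demethylation should remove both methoxy groups ortho to the carbonyl and keep the para one (a deactivated vinylogous ester oxygen), while the acidic methanol work-up transesterifies the aryl acetate, leaving a ring with two equivalent hydroxyls.

Step 3
Reactants: 5 (2,6-dihydroxy-4-methoxyphenyl)(3-hydroxyphenyl)methanone; 6 prenal (3-methylbut-2-enal)
Product: 7 (7-hydroxy-5-methoxy-2,2-dimethyl-2H-chromen-8-yl)(3-hydroxyphenyl)methanone
Conditions: EDDA (ethylenediammonium diacetate, 10 mol%), 6 (1.1 equiv), toluene, 100 °C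
Reagents that add atoms: none
Why: Amine-catalysed Knoevenagel-type condensation at the ring carbon between OH and OCH3, loss of water to an ortho-quinone methide and oxa-6π electrocyclisation should give the 2H-chromene as one regioisomer, since the two ortho-hydroxyls are equivalent and the acyl-deactivated 3-hydroxyphenyl ring does not react.

Step 4
Reactants: 7 (7-hydroxy-5-methoxy-2,2-dimethyl-2H-chromen-8-yl)(3-hydroxyphenyl)methanone
Product: 8 chromene diacetate: 8-(3-acetoxybenzoyl)-5-methoxy-2,2-dimethyl-2H-chromen-7-yl acetate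
Conditions: Ac2O, pyridine, DMAP (cat.), CH2Cl2, rt
Reagents that add atoms: acetic anhydride, CC(=O)OC(C)=O
Why: DMAP-catalysed O-acetylation should cap both phenols, including the hydrogen-bonded one, which keeps them out of the oxidation in step 5 and the triflation in step 7.

Step 5
Reactants: 8 chromene diacetate
Product: 9 epoxide diacetate: (3R,4R)-8-(3-acetoxybenzoyl)-3,4-epoxy-5-methoxy-2,2-dimethylchroman-7-yl acetate (cis-fused oxirane across C3–C4)
Conditions: (R,R)-(salen)MnCl [chloro((R,R)-N,N'-bis(3,5-di-tert-butylsalicylidene)cyclohexane-1,2-diaminato)manganese, trivalent manganese] (5 mol%), mCPBA, NMO, CH2Cl2, −78 °C; cold basic wash, used crude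
Reagents that add atoms: 3-chloroperbenzoic acid (mCPBA), OOC(=O)c1cccc(Cl)c1
Why: Jacobsen–Katsuki epoxidation, for which cis-disubstituted aryl-conjugated 2,2-dimethylchromenes are the best substrate class, should transfer oxygen from the pentavalent manganese oxo species to the face that gives the (3R,4R)-oxirane, and the anhydrous low-temperature protocol spares the acetates and the acid-labile epoxide.

Step 6
Reactants: 9 epoxide diacetate
Product: 10 chromanol diacetate: (3R)-8-(3-acetoxybenzoyl)-3-hydroxy-5-methoxy-2,2-dimethylchroman-7-yl acetate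
Conditions: H2 (1 atm), Pd/C (10% palladium on carbon), NaHCO3 (solid), EtOAc, 0 °C → rt
Reagents that add atoms: none
Why: Catalytic hydrogenolysis should cleave only the benzylic C4–O bond of the oxirane, so that C3 keeps its oxygen and its (R) configuration, while the hindered diaryl ketone and the acetates react more slowly under these buffered conditions.

Step 7
Reactants: 10 chromanol diacetate
Product: 12 dihydrobenzofuran diacetate: (2S)-7-(3-acetoxybenzoyl)-2-(2-hydroxypropan-2-yl)-4-methoxy-2,3-dihydrobenzofuran-6-yl acetate, via chromanyl triflate 11 (not isolated)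
Conditions: Tf2O, 2,6-lutidine, CH2Cl2, −78 °C; then THF/H2O, NaHCO3, −78 → 20 °C
Reagents that add atoms: water, O
Why: The secondary alcohol is triflated, and the equatorial C3–OTf bond, antiperiplanar to the C2–O1 ring bond, should ionise with backside participation of the ring oxygen (1,2-aryloxy shift through a bridged aryloxiranium ion), so that O1 becomes bonded to C3 and the positive charge passes to the gem-dimethyl carbon C2, where water adds to give the tertiary alcohol. The closest known reaction type is the solvolytic ring contraction of sulfonate- or DAST-activated 2,2-dimethylchroman-3-ols to 2-(propan-2-yl-substituted) 2,3-dihydrobenzofurans, and of pyranosides with an equatorial leaving group at C2 to 2,5-anhydro sugars. The five-membered ring is not closed by a cyclisation of its own: the O1–C3 bond forms by 3-exo-tet backside attack inside the six-membered ring and the O1–C2 bond then breaks, a contraction from six to five ring atoms. The new C2 stereocentre of the dihydrobenzofuran is controlled by the C3 centre of 10 through stereospecific inversion, (3R) giving (2S). The step needs oxygen migration in preference to methyl or hydride shift, to loss of triflic acid towards the chromene and to return of water at C3; the equatorial triflate geometry, the tertiary character of C2, the cold hindered base and the large excess of water should secure this, and the acetates keep both phenols out of the triflation.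

Step 8
Reactants: 12 dihydrobenzofuran diacetate
Product: 13 aryl iodide: (2S)-7-(3-acetoxybenzoyl)-2-(2-hydroxypropan-2-yl)-5-iodo-4-methoxy-2,3-dihydrobenzofuran-6-yl acetate
Conditions: NIS, TFA (cat.), MeCN, 0 °C → rt, dark
Reagents that add atoms: N-iodosuccinimide, O=C1CCC(=O)N1I
Why: Electrophilic aromatic iodination should occur at C5, the only unsubstituted position of the trioxygenated ring (ortho to OCH3, para to the ring oxygen), whereas the acetoxybenzoyl ring is deactivated and the tertiary alcohol is inert in the dark.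

Step 9
Reactants: 14 (S)-4-benzyloxazolidin-2-one; 15 senecioyl chloride (3-methylbut-2-enoyl chloride)
Product: 17 (S)-4-benzyl-3-(3-methylbut-2-enoyl)oxazolidin-2-one, via N-lithio oxazolidinone 16 (not isolated)
Conditions: n-BuLi, THF, −78 °C; then 15, −78 → 0 °C
Reagents that add atoms: none
Why: N-Acylation of the lithiated oxazolidinone by the acid chloride is the standard entry to Evans imides and does not touch the stereocentre of the auxiliary.

Step 10
Reactants: 18 isoprenol (3-methylbut-3-en-1-ol)
Product: 19 isoprenyl triflate (3-methylbut-3-en-1-yl trifluoromethanesulfonate)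
Conditions: Tf2O, pyridine, CH2Cl2, −30 °C; cold pentane filtration, used at once
Reagents that add atoms: trifluoromethanesulfonic anhydride, O=S(=O)(OS(=O)(=O)C(F)(F)F)C(F)(F)F
Why: O-Sulfonylation of the primary alcohol gives a triflate reactive enough for SN2 alkylation of an imide enolate at −78 °C, which the corresponding unactivated halide would not be.

Step 11
Reactants: 17 (S)-4-benzyl-3-(3-methylbut-2-enoyl)oxazolidin-2-one; 19 isoprenyl triflate
Product: 21 (4S)-4-benzyl-3-[(2S)-5-methyl-2-(prop-1-en-2-yl)hex-5-enoyl]oxazolidin-2-one, via sodium dienolate 20 (not isolated)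
Conditions: NaHMDS (1.05 equiv), THF, −78 °C; then 19, −78 → −40 °C
Reagents that add atoms: none
Why: Evans deconjugative alkylation: γ-deprotonation should give the chelated (Z)-sodium dienolate, which reacts at the α-carbon on the face opposite the benzyl group of the auxiliary, setting the (2S) centre and creating the isopropenyl group in the same event.

Step 12
Reactants: 21 (4S)-4-benzyl-3-[(2S)-5-methyl-2-(prop-1-en-2-yl)hex-5-enoyl]oxazolidin-2-one
Product: 22 (2S)-5-methyl-2-(prop-1-en-2-yl)hex-5-en-1-ol
Conditions: LiBH4, MeOH (1 equiv), Et2O, 0 °C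
Reagents that add atoms: none
Why: Reductive cleavage of the imide by LiBH4 should release the primary alcohol and the auxiliary, and is done at once so that the base-sensitive α-centre can no longer epimerise or move into conjugation.

Step 13
Reactants: 22 (2S)-5-methyl-2-(prop-1-en-2-yl)hex-5-en-1-ol
Product: 23 (3S)-3-(iodomethyl)-2,6-dimethylhepta-1,6-diene
Conditions: I2, PPh3, imidazole, CH2Cl2, 0 °C → rt
Reagents that add atoms: iodine, II
Why: Appel-type iodination (Garegg–Samuelsson conditions) is an SN2 displacement at the primary carbon and leaves the adjacent stereocentre untouched.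

Step 14
Reactants: 23 (3S)-3-(iodomethyl)-2,6-dimethylhepta-1,6-diene; 13 aryl iodide
Product: 25 coupled diacetate: (2S)-7-(3-acetoxybenzoyl)-2-(2-hydroxypropan-2-yl)-4-methoxy-5-[(2R)-5-methyl-2-(prop-1-en-2-yl)hex-5-en-1-yl]-2,3-dihydrobenzofuran-6-yl acetate, via alkylzinc iodide 24 (not isolated)
Conditions: Zn dust (BrCH2CH2Br/TMSCl-activated), LiCl, THF, 35 °C; then 13 (limiting, 24 in 1.6-fold excess), Pd(OAc)2 (5 mol%), SPhos (10 mol%), THF/NMP, 45 °C
Reagents that add atoms: none
Why: Negishi coupling: the primary alkylzinc iodide tolerates the ketone, the acetates and the tertiary alcohol, and the zerovalent palladium–SPhos catalyst should couple the doubly ortho-substituted aryl iodide with reductive elimination faster than β-hydride elimination, so the β-stereocentre is kept.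

Step 15
Reactants: 25 coupled diacetate
Product: 26 target: (3-hydroxyphenyl){(2S)-6-hydroxy-2-(2-hydroxypropan-2-yl)-4-methoxy-5-[(2R)-5-methyl-2-(prop-1-en-2-yl)hex-5-en-1-yl]-2,3-dihydrobenzofuran-7-yl}methanone
Conditions: K2CO3, MeOH, 0 °C → rt
Reagents that add atoms: none
Why: Carbonate-mediated methanolysis (Zemplén-type transesterification) should remove both aryl acetates, and nothing else in the molecule is base-labile or has an acidic stereocentre.

**Compound list**

1 | 3-acetoxybenzoic acid | CC(=O)Oc1cccc(C(=O)O)c1 | starting material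
2 | 1,3,5-trimethoxybenzene | COc1cc(OC)cc(OC)c1 | starting material
3 | 3-acetoxybenzoyl chloride | CC(=O)Oc1cccc(C(Cl)=O)c1 | intermediate (not isolated)
4 | (3-acetoxyphenyl)(2,4,6-trimethoxyphenyl)methanone | COc1cc(OC)c(C(=O)c2cccc(OC(C)=O)c2)c(OC)c1 | intermediate
5 | (2,6-dihydroxy-4-methoxyphenyl)(3-hydroxyphenyl)methanone | COc1cc(O)c(C(=O)c2cccc(O)c2)c(O)c1 | intermediate
6 | 3-methylbut-2-enal | CC(C)=CC=O | starting material
7 | (7-hydroxy-5-methoxy-2,2-dimethyl-2H-chromen-8-yl)(3-hydroxyphenyl)methanone | CC1(C)C=Cc2c(OC)cc(O)c(C(=O)c3cccc(O)c3)c2O1 | intermediate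
8 | 8-(3-acetoxybenzoyl)-5-methoxy-2,2-dimethyl-2H-chromen-7-yl acetate | CC1(C)C=Cc2c(OC)cc(OC(C)=O)c(C(=O)c3cccc(OC(C)=O)c3)c2O1 | intermediate
9 | (3R,4R)-8-(3-acetoxybenzoyl)-3,4-epoxy-5-methoxy-2,2-dimethylchroman-7-yl acetate | CC1(C)[C@@H]2O[C@@H]2c2c(OC)cc(OC(C)=O)c(C(=O)c3cccc(OC(C)=O)c3)c2O1 | intermediate
10 | (3R)-8-(3-acetoxybenzoyl)-3-hydroxy-5-methoxy-2,2-dimethylchroman-7-yl acetate | CC1(C)Oc2c(C(=O)c3cccc(OC(C)=O)c3)c(OC(C)=O)cc(OC)c2C[C@H]1O | intermediate
11 | (3R)-8-(3-acetoxybenzoyl)-5-methoxy-2,2-dimethyl-3-(trifluoromethanesulfonyloxy)chroman-7-yl acetate | CC1(C)Oc2c(C(=O)c3cccc(OC(C)=O)c3)c(OC(C)=O)cc(OC)c2C[C@H]1OS(=O)(=O)C(F)(F)F | intermediate (not isolated)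
12 | (2S)-7-(3-acetoxybenzoyl)-2-(2-hydroxypropan-2-yl)-4-methoxy-2,3-dihydrobenzofuran-6-yl acetate | CC(C)(O)[C@@H]1Cc2c(OC)cc(OC(C)=O)c(C(=O)c3cccc(OC(C)=O)c3)c2O1 | intermediate
13 | (2S)-7-(3-acetoxybenzoyl)-2-(2-hydroxypropan-2-yl)-5-iodo-4-methoxy-2,3-dihydrobenzofuran-6-yl acetate | CC(C)(O)[C@@H]1Cc2c(OC)c(I)c(OC(C)=O)c(C(=O)c3cccc(OC(C)=O)c3)c2O1 | intermediate
14 | (S)-4-benzyloxazolidin-2-one | O=C1N[C@@H](Cc2ccccc2)CO1 | starting material
15 | 3-methylbut-2-enoyl chloride | CC(C)=CC(Cl)=O | starting material
16 | N-lithio-(S)-4-benzyloxazolidin-2-one | [Li]N1[C@@H](Cc2ccccc2)COC1=O | intermediate (not isolated)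
17 | (S)-4-benzyl-3-(3-methylbut-2-enoyl)oxazolidin-2-one | CC(C)=CC(=O)N1[C@@H](Cc2ccccc2)COC1=O | intermediate
18 | 3-methylbut-3-en-1-ol | C=C(C)CCO | starting material
19 | 3-methylbut-3-en-1-yl trifluoromethanesulfonate | C=C(C)CCOS(=O)(=O)C(F)(F)F | intermediate
20 | sodium (Z)-dienolate of 17 (oxygen and isopropenyl cis) | C=C(C)/C=C(\[O-])N1[C@@H](Cc2ccccc2)COC1=O.[Na+] | intermediate (not isolated)
21 | (4S)-4-benzyl-3-[(2S)-5-methyl-2-(prop-1-en-2-yl)hex-5-enoyl]oxazolidin-2-one | C=C(C)CC[C@@H](C(C)=C)C(=O)N1[C@@H](Cc2ccccc2)COC1=O | intermediate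
22 | (2S)-5-methyl-2-(prop-1-en-2-yl)hex-5-en-1-ol | C=C(C)CC[C@@H](C(C)=C)CO | intermediate
23 | (3S)-3-(iodomethyl)-2,6-dimethylhepta-1,6-diene | C=C(C)CC[C@@H](C(C)=C)CI | intermediate
24 | [(2S)-5-methyl-2-(prop-1-en-2-yl)hex-5-en-1-yl]zinc iodide | C=C(C)CC[C@@H](C(C)=C)C[Zn]I | intermediate (not isolated)
25 | (2S)-7-(3-acetoxybenzoyl)-2-(2-hydroxypropan-2-yl)-4-methoxy-5-[(2R)-5-methyl-2-(prop-1-en-2-yl)hex-5-en-1-yl]-2,3-dihydrobenzofuran-6-yl acetate | CC(C)(O)[C@@H]1Cc2c(OC)c(C[C@@H](CCC(C)=C)C(C)=C)c(OC(C)=O)c(C(=O)c3cccc(OC(C)=O)c3)c2O1 | intermediate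
26 | (3-hydroxyphenyl){(2S)-6-hydroxy-2-(2-hydroxypropan-2-yl)-4-methoxy-5-[(2R)-5-methyl-2-(prop-1-en-2-yl)hex-5-en-1-yl]-2,3-dihydrobenzofuran-7-yl}methanone | CC(C)(O)[C@@H]1Cc2c(OC)c(C[C@@H](CCC(C)=C)C(C)=C)c(O)c(C(=O)c3cccc(O)c3)c2O1 | target

**Step count and risks**

Total step count: 15. Longest linear sequence: 10 steps (steps 1–8, 14, 15).

Steps most likely to fail:

1. Step 7. The aryloxiranium / tertiary cation may partition between hydration, loss of a methyl proton and return of water to C3, and a methyl or hydride shift may compete with the oxygen shift. Fallback, setting out from 10 and coming back at 12: chromanol 10 would be triflated as before but with 2,6-di-tert-butyl-4-methylpyridine and without water, and the solution warmed to rt, so that the same oxygen shift ends in proton loss and gives (2S)-7-(3-acetoxybenzoyl)-4-methoxy-2-(prop-1-en-2-yl)-2,3-dihydrobenzofuran-6-yl acetate F1. Markovnikov hydration of its 1,1-disubstituted alkene by hydrogen-atom transfer (Mukaiyama hydration: Co(acac)2, PhSiH3, O2, i-PrOH/THF, rt) should then return to 12, the tertiary alcohol now being installed by a radical instead of a cationic event.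

2. Step 14. Oxidative addition and transmetalation at the doubly ortho-substituted aryl iodide may be slow, so that β-hydride elimination or protodezincation takes over, and radical 1,2-vinyl migration during zinc insertion may scramble the side chain. Fallback, setting out from 23 (with 13) and coming back at 25: iodide 23 would undergo closed-shell iodine–lithium exchange (t-BuLi, Et2O, −78 °C) to [(2S)-5-methyl-2-(prop-1-en-2-yl)hex-5-en-1-yl]lithium F2, which is trapped with 9-methoxy-9-borabicyclo[3.3.1]nonane as lithium 9-methoxy-9-[(2S)-5-methyl-2-(prop-1-en-2-yl)hex-5-en-1-yl]-9-borabicyclo[3.3.1]nonan-9-uide F3. Base-free B-alkyl Suzuki–Miyaura coupling of this ate complex with 13 (PdCl2(dppf), DMF/THF, 50 °C) should give 25.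

3. Step 11. SN2 alkylation of the thermally fragile dienolate may be too slow, the homoallylic triflate may decompose, and the product may epimerise or reconjugate under excess base. Fallback, setting out from 17 and coming back at 21: imide 17 would be enolised with TiCl4 and i-Pr2NEt (CH2Cl2, −78 °C) to the trichlorotitanium (Z)-dienolate of 17 F4 and added to but-3-en-2-one (auxiliary-controlled Michael addition with the same facial sense) to give (4S)-4-benzyl-3-[(2S)-5-oxo-2-(prop-1-en-2-yl)hexanoyl]oxazolidin-2-one F5. Non-basic methylenation of the ketone (Takai–Lombardo: Zn, CH2Br2, TiCl4, THF, 0 °C) should return to 21, an activated acceptor replacing the unactivated electrophile.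

**Further compounds**

F1 | step 7 | (2S)-7-(3-acetoxybenzoyl)-4-methoxy-2-(prop-1-en-2-yl)-2,3-dihydrobenzofuran-6-yl acetate | CC(=C)[C@@H]1Cc2c(OC)cc(OC(C)=O)c(C(=O)c3cccc(OC(C)=O)c3)c2O1
F2 | step 14 | [(2S)-5-methyl-2-(prop-1-en-2-yl)hex-5-en-1-yl]lithium | C=C(C)CC[C@@H](C(C)=C)C[Li]
F3 | step 14 | lithium 9-methoxy-9-[(2S)-5-methyl-2-(prop-1-en-2-yl)hex-5-en-1-yl]-9-borabicyclo[3.3.1]nonan-9-uide | [Li+].CO[B-]1(C[C@@H](CCC(C)=C)C(C)=C)C2CCCC1CCC2
F4 | step 11 | trichlorotitanium (Z)-dienolate of 17 | C=C(C)/C=C(\O[Ti](Cl)(Cl)Cl)N1[C@@H](Cc2ccccc2)COC1=O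
F5 | step 11 | (4S)-4-benzyl-3-[(2S)-5-oxo-2-(prop-1-en-2-yl)hexanoyl]oxazolidin-2-one | CC(=O)CC[C@@H](C(C)=C)C(=O)N1[C@@H](Cc2ccccc2)COC1=O
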